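**Retrosynthetic overview**
- C5–O is disconnected last. The chelated 5-OH comes from carbonyl-directed Ru-catalysed C5–H oxygenation of 7,8,2',4'-tetramethoxyflavone, so no 5-OMe is carried through and cleaved.
- The C ring (C4–C3 and O1–C2 bonds) comes from 2-hydroxy-3,4-dimethoxybenzaldehyde and a β-keto sulfoxonium ylide by Rh(III) aldehydic C–H activation, carbene insertion and cyclodehydration. No chalcone or Baker–Venkataraman step is used.
- The ylide comes from 2,4-dimethoxybenzoyl chloride and dimethylsulfoxonium methylide, whose carbon becomes C3.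
- Ring order: rings A and B are bought, and the pyranone C ring (step 2) is the only ring formed.

Assumption: the target has no stereocentre and rotates freely about C2–C1', so it is achiral. The "single enantiomer" requirement therefore places no demand on the route.

**Step 1**
Reactants: 1 2,4-dimethoxybenzoyl chloride; 2 trimethylsulfoxonium iodide
Product: 4 2-(dimethyl(oxo)-λ6-sulfanylidene)-1-(2,4-dimethoxyphenyl)ethan-1-one, via dimethylsulfoxonium methylide 3 (not isolated)
Conditions: 2 (3.0 equiv), KOtBu (3.0 equiv), THF, reflux, 2 h; then 1 (1.0 equiv) in THF, 0 °C → rt, 3 h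
Reagents that add atoms: none
Why: This is a Corey–Chaykovsky-type C-acylation in which methylide 3 attacks the acid chloride and a second equivalent of 3 deprotonates the acylsulfoxonium salt, giving the bench-stable carbonyl-stabilised ylide 4 with no stereocentre formed.

**Step 2**
Reactants: 4 2-(dimethyl(oxo)-λ6-sulfanylidene)-1-(2,4-dimethoxyphenyl)ethan-1-one (1.2 equiv); 5 2-hydroxy-3,4-dimethoxybenzaldehyde
Product: 7 7,8,2',4'-tetramethoxyflavone [2-(2,4-dimethoxyphenyl)-7,8-dimethoxy-4H-chromen-4-one], via o-hydroxyaryl 1,3-diketone 6 (not isolated)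
Conditions: [Cp*RhCl2]2 (2.5 mol %), AgSbF6 (10 mol %), NaOAc (30 mol %), DCE, 100 °C, 16 h, N2; then TsOH·H2O (50 mol %), 80 °C, 2 h, same pot
Reagents that add atoms: none
Why: In this Rh(III)-catalysed aldehydic C–H activation/carbene migratory insertion/annulation, the phenoxide of 5 steers Cp*Rh(III) into the formyl C–H to form a five-membered acyl-rhodacycle, 4 loses DMSO to give a Rh carbene, and acyl migration plus protodemetalation give diketone 6, which cyclodehydrates through its only phenol so the 7,8-dimethoxy pattern is unambiguous and no stereocentre is formed.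

**Step 3**
Reactants: 7 7,8,2',4'-tetramethoxyflavone
Product: 9 5-hydroxy-2',4',7,8-tetramethoxyflavone [2-(2,4-dimethoxyphenyl)-5-hydroxy-7,8-dimethoxy-4H-chromen-4-one], via flavon-5-yl trifluoroacetate 8 (not isolated)
Conditions: [RuCl2(p-cymene)]2 (5 mol %), PhI(OCOCF3)2 (1.5 equiv, two portions), TFA/TFAA 3:1, 80 °C, 6 h, sealed tube; then aq Na2S2O3/NaHCO3, THF, rt, 1 h
Reagents that add atoms: [bis(trifluoroacetoxy)iodo]benzene (PIFA), O=C(OI(OC(=O)C(F)(F)F)c1ccccc1)C(F)(F)F
Why: In this ketone-directed Ru(II)/Ru(IV) C–H oxygenation, the C4 carbonyl forms a five-membered ruthenacycle at C5–H (the only peri C–H, activated by the para 8-OMe), PIFA oxidation and C–O reductive elimination give trifluoroacetate 8, which TFAA keeps masked against over-oxidation while protonation of the flavone in TFA deactivates both anisole rings towards PIFA, and mild hydrolysis then frees the chelated 5-OH with no stereocentre formed.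

**Compound list**
1 | 2,4-dimethoxybenzoyl chloride | COc1ccc(C(=O)Cl)c(OC)c1 | starting material
2 | trimethylsulfoxonium iodide | C[S+](C)(C)=O.[I-] | starting material
3 | dimethylsulfoxonium methylide | C=S(C)(C)=O | intermediate
4 | 2-(dimethyl(oxo)-λ6-sulfanylidene)-1-(2,4-dimethoxyphenyl)ethan-1-one | COc1ccc(C(=O)C=S(C)(C)=O)c(OC)c1 | intermediate
5 | 2-hydroxy-3,4-dimethoxybenzaldehyde | COc1ccc(C=O)c(O)c1OC | starting material
6 | 1-(2-hydroxy-3,4-dimethoxyphenyl)-3-(2,4-dimethoxyphenyl)propane-1,3-dione | COc1ccc(C(=O)CC(=O)c2ccc(OC)c(OC)c2O)c(OC)c1 | intermediate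
7 | 7,8,2',4'-tetramethoxyflavone | COc1ccc(-c2cc(=O)c3ccc(OC)c(OC)c3o2)c(OC)c1 | intermediate
8 | 2-(2,4-dimethoxyphenyl)-7,8-dimethoxy-4-oxo-4H-chromen-5-yl trifluoroacetate | COc1ccc(-c2cc(=O)c3c(OC(=O)C(F)(F)F)cc(OC)c(OC)c3o2)c(OC)c1 | intermediate
9 | 5-hydroxy-2',4',7,8-tetramethoxyflavone | COc1ccc(-c2cc(=O)c3c(O)cc(OC)c(OC)c3o2)c(OC)c1 | target

**Total step count:** 3. **Longest linear sequence:** 3 (1 → 4 → 7 → 9).

**Steps most likely to fail**

**Step 3 (highest risk).**
- PIFA may oxidise the dimethoxyarene rings.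
- If 8 is unmasked in the pot, PIFA may take the 5-oxy/8-methoxy pair on to the 5,8-quinone.
- The carbonyl is only a weak director.

The fallback installs O-8 late instead of O-5. It sets out from 4 and comes back at 9.
- The step 2 annulation is run on 4 with commercial 2-hydroxy-4,6-dimethoxybenzaldehyde. It passes through 1-(2-hydroxy-4,6-dimethoxyphenyl)-3-(2,4-dimethoxyphenyl)propane-1,3-dione F1 and gives 5,7,2',4'-tetramethoxyflavone F2.
- BCl3 (CH2Cl2, −78 → 0 °C) removes only the carbonyl-chelated 5-O-methyl group and gives 5-hydroxy-7,2',4'-trimethoxyflavone F3.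
- Elbs persulfate oxidation (K2S2O8, aq KOH/pyridine, rt) attacks C8, the position para to the phenolate. It gives potassium 2-(2,4-dimethoxyphenyl)-5-hydroxy-7-methoxy-4-oxo-4H-chromen-8-yl sulfate F4.
- Dilute HCl with Na2SO3 (90 °C) hydrolyses this to 5,8-dihydroxy-7,2',4'-trimethoxyflavone F5.
- MeI (1.0 equiv), K2CO3, acetone under N2 methylates only the non-chelated 8-OH and delivers 9.

**Step 2.**
- Ylide 4 can be consumed by its own ketone-directed ortho C–H activation.
- The acyl-rhodium species can decarbonylate.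
- The 2-methoxy group hinders the carbene insertion.

The fallback is an alkynone route. It sets out from 5 and comes back at 7.
- Commercial 1-ethynyl-2,4-dimethoxybenzene and n-BuLi (THF, −78 °C) give lithium (2,4-dimethoxyphenyl)acetylide F6.
- 2.2 equiv of this acetylide is added to 5. The first equivalent deprotonates the phenol. The product is racemic 1-(2-hydroxy-3,4-dimethoxyphenyl)-3-(2,4-dimethoxyphenyl)prop-2-yn-1-ol F7.
- MnO2 (CH2Cl2, rt) removes the transient stereocentre and gives 1-(2-hydroxy-3,4-dimethoxyphenyl)-3-(2,4-dimethoxyphenyl)prop-2-yn-1-one F8.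
- Catalytic DMAP in DMF effects 6-endo-dig oxa-Michael closure to 7 rather than 5-exo closure to the aurone.

**Step 1 (lowest risk).**
- The electron-rich, ortho-substituted acid chloride may react slowly.
- The product ylide can be acylated a second time.

The fallback changes the class of carbene precursor. It sets out from 1 and comes back at 7 through 6.
- 1 and TMSCHN2 (2 equiv, MeCN/THF, 0 °C) give 2-diazo-1-(2,4-dimethoxyphenyl)ethan-1-one F9 by Arndt–Eistert-type acylation.
- F9 is added slowly to 5 under the Rh(III) conditions of step 2. It loses nitrogen to form the same Rh carbene, and so gives 6 and then 7.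

**Further compounds**
F1 | step 3 | 1-(2-hydroxy-4,6-dimethoxyphenyl)-3-(2,4-dimethoxyphenyl)propane-1,3-dione | COc1ccc(C(=O)CC(=O)c2c(O)cc(OC)cc2OC)c(OC)c1
F2 | step 3 | 5,7,2',4'-tetramethoxyflavone | COc1ccc(-c2cc(=O)c3c(OC)cc(OC)cc3o2)c(OC)c1
F3 | step 3 | 5-hydroxy-7,2',4'-trimethoxyflavone | COc1ccc(-c2cc(=O)c3c(O)cc(OC)cc3o2)c(OC)c1
F4 | step 3 | potassium 2-(2,4-dimethoxyphenyl)-5-hydroxy-7-methoxy-4-oxo-4H-chromen-8-yl sulfate | COc1ccc(-c2cc(=O)c3c(O)cc(OC)c(OS(=O)(=O)[O-])c3o2)c(OC)c1.[K+]
F5 | step 3 | 5,8-dihydroxy-7,2',4'-trimethoxyflavone | COc1ccc(-c2cc(=O)c3c(O)cc(OC)c(O)c3o2)c(OC)c1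
F6 | step 2 | lithium (2,4-dimethoxyphenyl)acetylide | [Li]C#Cc1ccc(OC)cc1OC
F7 | step 2 | racemic 1-(2-hydroxy-3,4-dimethoxyphenyl)-3-(2,4-dimethoxyphenyl)prop-2-yn-1-ol | COc1ccc(C#CC(O)c2ccc(OC)c(OC)c2O)c(OC)c1
F8 | step 2 | 1-(2-hydroxy-3,4-dimethoxyphenyl)-3-(2,4-dimethoxyphenyl)prop-2-yn-1-one | COc1ccc(C#CC(=O)c2ccc(OC)c(OC)c2O)c(OC)c1
F9 | step 1 | 2-diazo-1-(2,4-dimethoxyphenyl)ethan-1-one | COc1ccc(C(=O)C=[N+]=[N-])c(OC)c1
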